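The route rests on cutting cyclohexene ring C at C9a–C9 (enamine carbon to carbinol) and C10–C11 (CHEt to CH–O). An intramolecular Diels–Alder reaction of a ring-fused 2-amidofuran (O–C9a=C1–C12=C11) with a tethered (E)-enol ether (C9=C10), followed by nitrogen-assisted opening of the oxygen bridge and a 1,2-hydride shift, closes ring C and the azepane in one operation. The step exploits the N–C9a=C1 enamine with oxygen at C11, the imprint of a 2-aminofuran, and the C9 carbinol, the imprint of an enol ether. The precursor is a bicyclic aminofuran salt acylated in situ by a chiral 5-propylideneoxolane-2-carboxylic acid derivative whose ring oxygen is a temporary bridge.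

Key step: step 12

Atom labels follow the target: ring A = N4, C3 (carries the side lactone C18–C21), C2, C1, C9a; ring B = N4, C5–C8, C9, C9a; ring C = C9a, C1, C12, C11, C10, C9; ring D = C11, C12, C13, C14(=O), O.

Assumption: compounds 16, 17 and 19–23 are carried as mixtures of C13 epimers (16 also at C1 and C12); these centres are left open in their SMILES and converge in steps 11 and 14.

**Tether (steps 1–5)**

Step 1
Reactants: 1 (2R)-2-aminohex-5-ynoic acid
Product: 2 (2R)-2-hydroxyhex-5-ynoic acid
Conditions: NaNO2, 1 M aq. H2SO4, 0 °C to rt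
Reagents that add atoms: water, O
Why: Diazotization of the α-amino acid proceeds with retention (double inversion through the α-lactone) and gives the (R)-α-hydroxy acid.

Step 2
Reactants: 2 (2R)-2-hydroxyhex-5-ynoic acid
Product: 3 methyl (2R)-2-hydroxyhex-5-ynoate
Conditions: MeOH, H2SO4 (cat.), rt
Reagents that add atoms: methanol, CO
Why: Fischer esterification masks the acid so that only the hydroxyl group can attack the alkyne in step 3.

Step 3
Reactants: 3 methyl (2R)-2-hydroxyhex-5-ynoate
Product: 4 methyl (2R,5E)-5-(iodomethylidene)oxolane-2-carboxylate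
Conditions: N-iodosuccinimide, NaHCO3, MeCN, 0 °C to rt, dark
Reagents that add atoms: N-iodosuccinimide, O=C1CCC(=O)N1I
Why: Iodoetherification (5-exo-dig) adds oxygen and iodine anti across the terminal alkyne, which fixes the enol ether geometry with O trans to I.

Step 4
Reactants: 4 methyl (2R,5E)-5-(iodomethylidene)oxolane-2-carboxylate
Product: 5 methyl (2R,5E)-5-propylideneoxolane-2-carboxylate
Conditions: Et2Zn, PdCl2(dppf) (5 mol %), THF, 50 °C
Reagents that add atoms: diethylzinc, CC[Zn]CC
Why: Negishi coupling replaces iodine by ethyl with retention of alkene geometry, so the ethyl group ends trans to the ring oxygen (E), the geometry that later places O9 and H10 cis.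

Step 5
Reactants: 5 methyl (2R,5E)-5-propylideneoxolane-2-carboxylate
Product: 6 lithium (2R,5E)-5-propylideneoxolane-2-carboxylate
Conditions: LiOH·H2O (1.05 equiv), THF/H2O, 0 °C; freeze-dry
Reagents that add atoms: lithium hydroxide, [Li+].[OH-]
Why: Saponification; the acid-labile but base-stable enol ether is kept as the lithium salt and never acidified.

**Michael acceptor (step 6)**

Step 6
Reactants: 7 2,2-dimethoxyacetaldehyde; 8 methyl 2-(triphenyl-λ5-phosphanylidene)acetate
Product: 9 methyl (2E)-4,4-dimethoxybut-2-enoate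
Conditions: CH2Cl2/H2O, rt
Reagents that add atoms: none
Why: Wittig reaction of a stabilised ylide gives the E enoate.

**Core (steps 7–16)**

Step 7
Reactants: 10 tert-butyl (2R)-2-(hydroxymethyl)-5-oxopyrrolidine-1-carboxylate
Product: 11 tert-butyl (2R)-2-formyl-5-oxopyrrolidine-1-carboxylate
Conditions: Dess–Martin periodinane, CH2Cl2, 0 °C to rt
Reagents that add atoms: none
Why: Dess–Martin oxidation under non-basic conditions should give the epimerizable α-amino aldehyde with C3 intact; it is used at once.

Step 8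
Reactants: 11 tert-butyl (2R)-2-formyl-5-oxopyrrolidine-1-carboxylate; 12 ethyl 2-(bromomethyl)prop-2-enoate
Product: 14 tert-butyl (2R)-2-[(2S)-4-methylidene-5-oxooxolan-2-yl]-5-oxopyrrolidine-1-carboxylate, via homoallylic alcohol 13 (not isolated)
Conditions: Zn dust, THF/sat. aq. NH4Cl, 0 °C to rt; then p-TsOH·H2O (cat.), CH2Cl2, rt
Reagents that add atoms: none
Why: Zinc-mediated Barbier allylation (Dreiding–Schmidt reaction) under Felkin–Anh control, with the non-chelating N-Boc-lactam nitrogen as the polar α-substituent, should set C18 anti to N4, and acid-catalysed lactonization closes the α-methylene-γ-butyrolactone.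

Step 9
Reactants: 14 tert-butyl (2R)-2-[(2S)-4-methylidene-5-oxooxolan-2-yl]-5-oxopyrrolidine-1-carboxylate
Product: 15 tert-butyl (2R)-2-[(2S,4S)-4-methyl-5-oxooxolan-2-yl]-5-oxopyrrolidine-1-carboxylate
Conditions: H2 (1 atm), Rh/Al2O3 (5 wt %), EtOAc, rt
Reagents that add atoms: none
Why: Heterogeneous hydrogenation delivers hydrogen to the face of the exocyclic alkene opposite the C18 substituent and so sets the cis C20 methyl group.

Step 10
Reactants: 15 tert-butyl (2R)-2-[(2S,4S)-4-methyl-5-oxooxolan-2-yl]-5-oxopyrrolidine-1-carboxylate; 9 methyl (2E)-4,4-dimethoxybut-2-enoate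
Product: 16 tert-butyl (5R)-3-(1,1,4-trimethoxy-3-methyl-4-oxobutan-2-yl)-5-[(2S,4S)-4-methyl-5-oxooxolan-2-yl]-2-oxopyrrolidine-1-carboxylate
Conditions: LiN(SiMe3)2, THF, −78 °C; 9; then MeI, DMPU, −78 to −40 °C
Reagents that add atoms: iodomethane, CI
Why: LiN(SiMe3)2 removes the most acidic and least hindered C–H (the N-Boc-lactam CH2), the enolate adds to 9 on the face opposite the C3 substituent (Michael addition) and the ester enolate so formed is methylated in the same flask (tandem Michael addition–alkylation); C1 and C12 need no control because both become sp2 in step 11, and C13 is set in step 14.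

Step 11
Reactants: 16 tert-butyl (5R)-3-(1,1,4-trimethoxy-3-methyl-4-oxobutan-2-yl)-5-[(2S,4S)-4-methyl-5-oxooxolan-2-yl]-2-oxopyrrolidine-1-carboxylate
Product: 17 (5R)-3-(1-methoxy-1-oxopropan-2-yl)-5-[(2S,4S)-4-methyl-5-oxooxolan-2-yl]-4,5-dihydro-2H-furo[2,3-b]pyrrol-6-ium trifluoroacetate
Conditions: CF3CO2H/CH2Cl2 (1:4), 0 °C to rt; evaporate
Reagents that add atoms: trifluoroacetic acid, OC(=O)C(F)(F)F
Why: Acid removes the Boc group and ionizes the acetal, the lactam oxygen closes onto the oxocarbenium ion (5-exo) and loss of methanol aromatizes the new ring (Paal–Knorr-type cyclodehydration of a γ-oxo amide), the bicyclic 2-aminofuran being stored as its C-protonated iminium salt.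

Step 12
Reactants: 6 lithium (2R,5E)-5-propylideneoxolane-2-carboxylate; 17 bicyclic 2-aminofuran trifluoroacetate
Product: 21 pentacyclic enamide keto ester, via mixed anhydride 18 (not isolated), via 2-amidofuran 19 (not isolated), via oxygen-bridged cycloadduct 20 (not isolated)
Conditions: t-BuCOCl, THF, 0 °C (6 to 18); 17, 2,6-lutidine, CH2Cl2, −40 °C to rt; cold aq. NaHCO3 wash; PhMe, 90 °C
Reagents that add atoms: none
Why: The carboxylate is activated as pivalic mixed anhydride 18, which acylates the nitrogen of the aminofuran set free from 17 to give 2-amidofuran 19; on heating, its furan (4π: C9a=C1–C12=C11) adds the tethered enol ether (2π: C9=C10) in an intramolecular Diels–Alder reaction, the oxygen bridge of adduct 20 opens under nitrogen assistance and a 1,2-hydride shift from C11 to C12 gives 21, the known cycloaddition–ring-opening cascade of 2-amidofurans that carry a dienophile on an N-acyl tether. Ring C is closed by the [4+2] cycloaddition and ring B by the same C9a–C9 bond, the tether N4–C5(=O)–C6–O–C9 closing a six-membered ring in the transition state while C6–C8 ride along as a bridged oxolane. C9 is controlled by the C6 stereocentre of the tether (the furan can only reach the alkene face cis to the C6 carbonyl group, and the bridged bicycle ties 6R to 9R), C10 by the E geometry of the enol ether through suprafacial addition (O9 and H10 cis), and C12 by the suprafacial hydride shift on the face away from the former oxygen bridge of the exo-tether adduct. The step needs N-acylation without loss of the C6 configuration, which the mixed anhydride and the weak base 2,6-lutidine (no ketene) should secure.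

Step 13
Reactants: 21 pentacyclic enamide keto ester
Product: 23 ring D lactone (C13 epimers), via hydroxy ester 22 (not isolated)
Conditions: NaBH4, MeOH/CH2Cl2, −40 °C to rt
Reagents that add atoms: none
Why: Hydride should add to the C11 ketone from the face opposite the C12 side chain and the C9 oxygen bridge (substrate-controlled ketone reduction), and the resulting cis γ-hydroxy ester lactonizes to ring D in the same flask.

Step 14
Reactants: 23 ring D lactone (C13 epimers)
Product: 24 ring D lactone, single (13R) epimer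
Conditions: LiN(i-Pr)2 (2.5 equiv), THF, −78 to −40 °C; then 2,6-di-tert-butyl-4-methylphenol, −78 °C
Reagents that add atoms: none
Why: Double deprotonation of both lactones followed by kinetic protonation on the less hindered faces (convex face of ring D, face opposite the C18 substituent in the side lactone) should set C13 with the methyl group cis to C1 and re-affirm the cis C20 methyl group.

Step 15
Reactants: 24 ring D lactone, single (13R) epimer
Product: 25 9-hydroxy lactam (5-oxo derivative of the target)
Conditions: SmI2, HMPA, MeOH, THF, −20 °C to rt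
Reagents that add atoms: none
Why: Single-electron reduction of the lactam carbonyl by SmI2 expels the α-alkoxide (reductive cleavage of an α-heterosubstituted carbonyl compound), which frees the C9 tertiary alcohol with its configuration untouched and turns C6 into CH2.

Step 16
Reactants: 25 9-hydroxy lactam
Product: 26 target (CNP0186848.1)
Conditions: Zn(OAc)2 (10 mol %), (EtO)3SiH, THF, 40 °C; then KF, MeOH
Reagents that add atoms: none
Why: Zinc-catalysed hydrosilylation reduces the tertiary lactam chemoselectively to the amine in the presence of the two γ-lactones and so completes the N4–C9a=C1 enamine of the target.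

**Compound list**

1 | (2R)-2-aminohex-5-ynoic acid | C#CCC[C@@H](N)C(=O)O | starting material
2 | (2R)-2-hydroxyhex-5-ynoic acid | C#CCC[C@@H](O)C(=O)O | intermediate
3 | methyl (2R)-2-hydroxyhex-5-ynoate | C#CCC[C@@H](O)C(=O)OC | intermediate
4 | methyl (2R,5E)-5-(iodomethylidene)oxolane-2-carboxylate | COC(=O)[C@H]1CC/C(=C\I)O1 | intermediate
5 | methyl (2R,5E)-5-propylideneoxolane-2-carboxylate | COC(=O)[C@H]1CC/C(=C\CC)O1 | intermediate
6 | lithium (2R,5E)-5-propylideneoxolane-2-carboxylate | [Li+].[O-]C(=O)[C@H]1CC/C(=C\CC)O1 | intermediate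
7 | 2,2-dimethoxyacetaldehyde | COC(OC)C=O | starting material
8 | methyl 2-(triphenyl-λ5-phosphanylidene)acetate | COC(=O)C=P(c1ccccc1)(c1ccccc1)c1ccccc1 | starting material
9 | methyl (2E)-4,4-dimethoxybut-2-enoate | COC(=O)/C=C/C(OC)OC | intermediate
10 | tert-butyl (2R)-2-(hydroxymethyl)-5-oxopyrrolidine-1-carboxylate | CC(C)(C)OC(=O)N1C(=O)CC[C@@H]1CO | starting material
11 | tert-butyl (2R)-2-formyl-5-oxopyrrolidine-1-carboxylate | CC(C)(C)OC(=O)N1C(=O)CC[C@@H]1C=O | intermediate
12 | ethyl 2-(bromomethyl)prop-2-enoate | CCOC(=O)C(=C)CBr | starting material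
13 | tert-butyl (2R)-2-[(1S)-3-(ethoxycarbonyl)-1-hydroxybut-3-en-1-yl]-5-oxopyrrolidine-1-carboxylate (homoallylic alcohol, not isolated) | CC(C)(C)OC(=O)N1C(=O)CC[C@@H]1[C@@H](O)CC(=C)C(=O)OCC | intermediate
14 | tert-butyl (2R)-2-[(2S)-4-methylidene-5-oxooxolan-2-yl]-5-oxopyrrolidine-1-carboxylate | CC(C)(C)OC(=O)N1C(=O)CC[C@@H]1[C@@H]2CC(=C)C(=O)O2 | intermediate
15 | tert-butyl (2R)-2-[(2S,4S)-4-methyl-5-oxooxolan-2-yl]-5-oxopyrrolidine-1-carboxylate | CC(C)(C)OC(=O)N1C(=O)CC[C@@H]1[C@@H]2C[C@H](C)C(=O)O2 | intermediate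
16 | tert-butyl (5R)-3-(1,1,4-trimethoxy-3-methyl-4-oxobutan-2-yl)-5-[(2S,4S)-4-methyl-5-oxooxolan-2-yl]-2-oxopyrrolidine-1-carboxylate (diastereomer mixture at C1, C12, C13) | CC(C)(C)OC(=O)N1C(=O)C(C(C(OC)OC)C(C)C(=O)OC)C[C@@H]1[C@@H]2C[C@H](C)C(=O)O2 | intermediate
17 | (5R)-3-(1-methoxy-1-oxopropan-2-yl)-5-[(2S,4S)-4-methyl-5-oxooxolan-2-yl]-4,5-dihydro-2H-furo[2,3-b]pyrrol-6-ium trifluoroacetate (C-protonated bicyclic 2-aminofuran; C13 epimers) | COC(=O)C(C)C1=C2C[C@@H]([NH+]=C2OC1)[C@@H]3C[C@H](C)C(=O)O3.[O-]C(=O)C(F)(F)F | intermediate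
18 | (2R,5E)-5-propylideneoxolane-2-carboxylic 2,2-dimethylpropanoic anhydride (mixed anhydride, not isolated) | CC(C)(C)C(=O)OC(=O)[C@H]1CC/C(=C\CC)O1 | intermediate
19 | methyl 2-{(5R)-5-[(2S,4S)-4-methyl-5-oxooxolan-2-yl]-6-[(2R,5E)-5-propylideneoxolane-2-carbonyl]-5,6-dihydro-4H-furo[2,3-b]pyrrol-3-yl}propanoate (2-amidofuran, not isolated; C13 epimers) | COC(=O)C(C)c1coc2c1C[C@@H](N2C(=O)[C@H]3CC/C(=C\CC)O3)[C@@H]4C[C@H](C)C(=O)O4 | intermediate
20 | exo oxygen-bridged [4+2] cycloadduct (7-oxabicyclo[2.2.1]hept-2-ene core: oxygen bridges C9a and C11, C1=C12 retained; C9a S, C11 S, C6 R, other centres as in 21; not isolated) | CC[C@H]1[C@@H]2O[C@]36N(C(=O)[C@H]4CC[C@@]13O4)[C@@H]([C@@H]5C[C@H](C)C(=O)O5)CC6=C2C(C)C(=O)OC | intermediate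
21 | pentacyclic enamide keto ester: rings A, B and C closed, C11 ketone, C12 carries CH(CH3)CO2CH3, N4–C5 lactam, C6–O–C9 ether bridge (C3, C9, C10, C12, C18, C20 arranged as in the target; C6 R; C13 epimers) | CC[C@H]1C(=O)[C@H](C(C)C(=O)OC)C2=C3N(C(=O)[C@H]4CC[C@]31O4)[C@@H]([C@@H]5C[C@H](C)C(=O)O5)C2 | intermediate
22 | C11 alcohol of 21 (hydroxyl cis to the C12 side chain; not isolated) | CC[C@H]1[C@H](O)[C@H](C(C)C(=O)OC)C2=C3N(C(=O)[C@H]4CC[C@]31O4)[C@@H]([C@@H]5C[C@H](C)C(=O)O5)C2 | intermediate
23 | ring D lactone: C11–O–C14 γ-lactone closed, lactam and C6–O–C9 bridge retained (C13 epimers) | CC[C@H]1[C@@H]2OC(=O)C(C)[C@@H]2C2=C3N(C(=O)[C@H]4CC[C@]31O4)[C@@H]([C@@H]5C[C@H](C)C(=O)O5)C2 | intermediate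
24 | ring D lactone as the single (13R) epimer (methyl cis to C1) | CC[C@H]1[C@@H]2OC(=O)[C@H](C)[C@@H]2C2=C3N(C(=O)[C@H]4CC[C@]31O4)[C@@H]([C@@H]5C[C@H](C)C(=O)O5)C2 | intermediate
25 | 9-hydroxy lactam: 5-oxo derivative of the target (C6 is CH2, C9–OH free) | CC[C@H]1[C@@H]2OC(=O)[C@H](C)[C@@H]2C2=C3N(C(=O)CCC[C@]31O)[C@@H]([C@@H]4C[C@H](C)C(=O)O4)C2 | intermediate
26 | CNP0186848.1 | CC[C@H]1[C@@H]2OC(=O)[C@H](C)[C@@H]2C2=C3N(CCCC[C@]31O)[C@@H]([C@@H]1C[C@H](C)C(=O)O1)C2 | target

**Step count**

Total: 16 steps. Longest linear sequence: 10 steps (10 to 26 through steps 7–16; the tether branch 1 to 6 followed by steps 12–16 is equally long).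

**Steps most likely to fail**

1. Step 12. The cycloaddition pairs two electron-rich π systems and may be slower than hydrolytic or oxidative ring opening of amidofuran 19. The fallback sets out from iodide 4 and returns at 21. Sonogashira coupling of 4 with ethynyltrimethylsilane (PdCl2(PPh3)2, CuI, Et3N) should give methyl (2R,5E)-5-[3-(trimethylsilyl)prop-2-yn-1-ylidene]oxolane-2-carboxylate F1. LiOH then saponifies the ester and removes the silyl group to give lithium (2R,5E)-5-(prop-2-yn-1-ylidene)oxolane-2-carboxylate F2. Under the protocol of step 12 with 17 this passes through the pivalic mixed anhydride F3, the enynyl 2-amidofuran F4 and the oxygen-bridged cycloadduct F5 to the 10-ethynyl keto ester F6, the conjugated enyne being the smaller and more reactive 2π partner. Hydrogenation of the alkyne (H2, Pd/C, EtOAc) then gives 21.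

2. Step 11. The nitrogen-unprotected aminofuran may be lost by ring opening or self-condensation while the salt is made or neutralised. The fallback sets out from 16 and returns at 19. With pyridinium p-toluenesulfonate (cat.) in toluene at 90 °C the Boc group stays on and the cyclodehydration should give the N-Boc 2-amidofuran F7, a stable carbamate. t-BuMe2SiOTf and 2,6-lutidine convert it into the tert-butyldimethylsilyl carbamate F8. n-Bu4NF in the presence of mixed anhydride 18 then releases the carbamate anion, which loses CO2 and is acylated to 19; heating as in step 12 carries 19 on to 21.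

3. Step 10. Proton transfer from the lactam or lactone α-C–H to the ester enolate before it is methylated would place the methyl group on the wrong carbon. The fallback sets out from 7 and 15 and returns at 16. Wittig reaction of 7 with commercial methyl 2-(triphenyl-λ5-phosphanylidene)propanoate gives methyl (2E)-4,4-dimethoxy-2-methylbut-2-enoate F9, which already carries the C13 methyl group. Michael addition of the lithium enolate of 15 to F9 followed by aqueous quench gives 16 without any alkylation step.

Further compounds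
F1 | step 12 | methyl (2R,5E)-5-[3-(trimethylsilyl)prop-2-yn-1-ylidene]oxolane-2-carboxylate | COC(=O)[C@H]1CC/C(=C\C#C[Si](C)(C)C)O1
F2 | step 12 | lithium (2R,5E)-5-(prop-2-yn-1-ylidene)oxolane-2-carboxylate | [Li+].[O-]C(=O)[C@H]1CC/C(=C\C#C)O1
F3 | step 12 | (2R,5E)-5-(prop-2-yn-1-ylidene)oxolane-2-carboxylic 2,2-dimethylpropanoic anhydride | CC(C)(C)C(=O)OC(=O)[C@H]1CC/C(=C\C#C)O1
F4 | step 12 | enynyl 2-amidofuran (19 with ethynyl in place of ethyl) | COC(=O)C(C)c1coc2c1C[C@@H](N2C(=O)[C@H]3CC/C(=C\C#C)O3)[C@@H]4C[C@H](C)C(=O)O4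
F5 | step 12 | oxygen-bridged cycloadduct (20 with ethynyl in place of ethyl) | C#C[C@H]1[C@@H]2O[C@]36N(C(=O)[C@H]4CC[C@@]13O4)[C@@H]([C@@H]5C[C@H](C)C(=O)O5)CC6=C2C(C)C(=O)OC
F6 | step 12 | 10-ethynyl keto ester (21 with ethynyl in place of ethyl) | C#C[C@H]1C(=O)[C@H](C(C)C(=O)OC)C2=C3N(C(=O)[C@H]4CC[C@]31O4)[C@@H]([C@@H]5C[C@H](C)C(=O)O5)C2
F7 | step 11 | tert-butyl (5R)-3-(1-methoxy-1-oxopropan-2-yl)-5-[(2S,4S)-4-methyl-5-oxooxolan-2-yl]-4,5-dihydro-6H-furo[2,3-b]pyrrole-6-carboxylate | COC(=O)C(C)c1coc2c1C[C@@H](N2C(=O)OC(C)(C)C)[C@@H]3C[C@H](C)C(=O)O3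
F8 | step 11 | tert-butyldimethylsilyl (5R)-3-(1-methoxy-1-oxopropan-2-yl)-5-[(2S,4S)-4-methyl-5-oxooxolan-2-yl]-4,5-dihydro-6H-furo[2,3-b]pyrrole-6-carboxylate | COC(=O)C(C)c1coc2c1C[C@@H](N2C(=O)O[Si](C)(C)C(C)(C)C)[C@@H]3C[C@H](C)C(=O)O3
F9 | step 10 | methyl (2E)-4,4-dimethoxy-2-methylbut-2-enoate | COC(=O)/C(C)=C/C(OC)OC
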